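**Plan**

1. Numbering (hydroazulene, kept for all bicyclic compounds): C3 = C(OH)iPr, C3a = ring-fusion CH, C4 = C–OBz, C5 = CH2, C6 = C–CH3, C7 = CH, C8 = C–OAng, C8a = C–CH3; α is the face of the C8a methyl, β the opposite face. Late cuts: C8–O angelate, C3–iPr (to a C3 ketone), C4–O benzoate, C4–H (to a C4 ketone), C6–CH3 (to an enol triflate).
2. Central cut: the C4–C5 and C8–C8a bonds of the seven-membered ring together. This gives a C4–C3a–C8a unit (a cyclopentenyl acylsilane, C4 = acyl carbon) and a C5–C6–C7–C8 unit (the methyl-ketone enolate of an (E)-4-alkoxybut-3-en-2-one).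
3. Enabling feature: with C4 as enol ether (C3a=C4) and C6 as enolate (C6=C7), the seven-membered ring is a cyclohepta-1,4-diene with the C5 methylene between the alkenes and the sp3 atoms C8/C8a adjacent. That is the product pattern of the strain-driven ring expansion of a cis-1,2-dialkenylcyclopropane C4–C5–C6; the C4 oxygen lets an acylsilane act as a 1-oxyvinylcarbene equivalent (Brook shift), and the C6 oxygen later becomes the methyl group.
4. Forward order: five-membered ring from 2-bromo-3-methylcyclopentenone (four steps to the acylsilane); seven-membered ring annulated in one pot; then C6 methyl, C4 carbinol, C3 carbinol, two esters.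
5. Stereochemistry: one reagent-controlled step (CBS reduction, C3 carbinol), then relay. The C3–OTIPS group directs the annulation (C8a; C8 fixed relative to it by the boat transition state); C3a comes from protonation anti to the α groups; C4 from hydride delivered by the C3 hydroxyl; C3 is finally re-set by isopropyl addition anti to the angular methyl.

Key step: step 6

Assumption: 2-bromo-3-methylcyclopent-2-en-1-one (1) is taken as a catalogue compound, and PhMe2SiLi is used as a THF stock solution made beforehand from PhMe2SiCl and lithium.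

**Route**

Step 1
Reactants: 1 2-bromo-3-methylcyclopent-2-en-1-one
Product: 2 (1S)-2-bromo-3-methylcyclopent-2-en-1-ol
Conditions: (R)-2-methyl-CBS-oxazaborolidine [(3aR)-1-methyl-3,3-diphenyltetrahydro-1H,3H-pyrrolo[1,2-c][1,3,2]oxazaborole] (10 mol%), BH3·SMe2, THF, −20 °C; MeOH quench
Reagents that add atoms: none
Why: Corey–Bakshi–Shibata reduction, in which the oxazaborolidine–borane complex binds the ketone with the larger 2-bromovinyl flank away from the catalyst and delivers hydride to one enantioface, so that the (R)-catalyst should set the carbinol as (S), as is precedented for 2-bromocycloalkenones.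

Step 2
Reactants: 2 (1S)-2-bromo-3-methylcyclopent-2-en-1-ol
Product: 3 {[(1S)-2-bromo-3-methylcyclopent-2-en-1-yl]oxy}tri(propan-2-yl)silane
Conditions: TIPSOTf, 2,6-lutidine, CH2Cl2, 0 °C
Reagents that add atoms: triisopropylsilyl trifluoromethanesulfonate, CC(C)[Si](C(C)C)(C(C)C)OS(=O)(=O)C(F)(F)F
Why: Standard silylation of a secondary allylic alcohol with a silyl triflate and a hindered base; the bulky TIPS group is chosen because it later shields one face of the cyclopentene and resists O-to-C silyl shift in the vinyllithium.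

Step 3
Reactants: 3 {[(1S)-2-bromo-3-methylcyclopent-2-en-1-yl]oxy}tri(propan-2-yl)silane
Product: 5 {(5S)-2-methyl-5-[(triisopropylsilyl)oxy]cyclopent-1-en-1-yl}(morpholin-4-yl)methanone, via vinyllithium 4 (not isolated)
Conditions: t-BuLi (2.1 equiv), THF, −78 °C; then 4-morpholinecarbonyl chloride, −78 to 0 °C
Reagents that add atoms: 4-morpholinecarbonyl chloride, O=C(Cl)N1CCOCC1
Why: Bromine–lithium exchange gives a vinyllithium that cannot β-eliminate within the five-membered ring, and its acylation by the carbamoyl chloride (nucleophilic acyl substitution) should give the tertiary amide without touching the stereocenter.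

Step 4
Reactants: 5 {(5S)-2-methyl-5-[(triisopropylsilyl)oxy]cyclopent-1-en-1-yl}(morpholin-4-yl)methanone
Product: 6 [dimethyl(phenyl)silyl]{(5S)-2-methyl-5-[(triisopropylsilyl)oxy]cyclopent-1-en-1-yl}methanone
Conditions: PhMe2SiLi, THF, −78 °C; then aq. NH4Cl
Reagents that add atoms: dimethylphenylsilyllithium, [Li][Si](C)(C)c1ccccc1
Why: Silyllithium addition to a morpholine amide gives a stable tetrahedral adduct that collapses to the acylsilane only on work-up, which prevents over-addition, while the fully substituted β-carbon disfavours 1,4-addition (acylsilane synthesis from morpholine amides).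

Step 5
Reactants: 7 but-3-yn-2-one; 8 (4-methoxyphenyl)methanol
Product: 9 (3E)-4-[(4-methoxybenzyl)oxy]but-3-en-2-one
Conditions: 1,4-diazabicyclo[2.2.2]octane (10 mol%), CH2Cl2, 0 °C to rt
Reagents that add atoms: none
Why: Amine-catalysed oxa-Michael addition of the alcohol to the ynone through the ammonium allenolate should give the thermodynamically favoured (E)-β-alkoxy enone.

Step 6
Reactants: 9 (3E)-4-[(4-methoxybenzyl)oxy]but-3-en-2-one; 6 [dimethyl(phenyl)silyl]{(5S)-2-methyl-5-[(triisopropylsilyl)oxy]cyclopent-1-en-1-yl}methanone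
Product: 14 (3S,8R,8aS)-4-{[dimethyl(phenyl)silyl]oxy}-8-[(4-methoxybenzyl)oxy]-8a-methyl-3-[(triisopropylsilyl)oxy]-1,2,3,5,8,8a-hexahydroazulen-6-yl trifluoromethanesulfonate, via lithium dienolate 10 (not isolated), via acylsilane 1,2-adduct alkoxide 11 (not isolated), via cis-dialkenylcyclopropanolate 12 (not isolated), via ring-expanded lithium enolate 13 (not isolated)
Conditions: LDA, THF, −78 °C; then 6, −80 to −30 °C; then PhNTf2, −78 to 0 °C; aq. NH4Cl
Reagents that add atoms: N-phenylbis(trifluoromethanesulfonimide), O=S(=O)(N(c1ccccc1)S(=O)(=O)C(F)(F)F)C(F)(F)F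
Why: The kinetic dienolate 10 adds 1,2 to the highly electrophilic acylsilane carbonyl (11, making C4–C5), a 1,2-Brook shift of silicon from carbon to oxygen releases a siloxyallyl carbanion that is trapped at once by the β-ketone carbonyl to give the cis-1,2-dialkenylcyclopropanolate 12, and release of cyclopropane strain together with the oxyanion should drive a [3,3] shift below −30 °C that breaks the C4–C6 cyclopropane bond and makes C8–C8a, after which PhNTf2 captures the regiodefined enolate 13. The closest known reaction type is the Brook rearrangement-mediated [3+4] annulation of alkenoylsilanes with lithium enolates of alkenyl methyl ketones (the anionic counterpart of tandem cyclopropanation/Cope rearrangement), combined with standard triflimide trapping of a lithium enolate. The three-membered ring closes 3-exo-trig, whereas the seven-membered ring is not closed by a cyclization but arises by sigmatropic ring expansion through a boat transition state (net [3+4]). C8 and C8a are set relative to each other by the boat geometry, since the (E)-enol ether places OPMB exo and the ring-locked alkene places the C8a methyl (cis to the acyl carbon) endo, so that OPMB and methyl end trans; their absolute sense is set by the C3 OTIPS group, anti to which the ketone carbon should bond to C4, so that the second alkenyl arm, and hence C8, engages the cyclopentene face opposite the silyl ether. The step needs 1,2-addition in preference to 1,4-addition or γ-deprotonation (secured by the carbonyl-like reactivity of the acylsilane at −80 °C and the fully substituted β-carbon), facial control (bulky OTIPS against H at C3), and an enolate 13 that keeps its regiochemistry (trapped cold before β-elimination of the PMB alkoxide or proton transfer can occur).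

Step 7
Reactants: 14 (3S,8R,8aS)-4-{[dimethyl(phenyl)silyl]oxy}-8-[(4-methoxybenzyl)oxy]-8a-methyl-3-[(triisopropylsilyl)oxy]-1,2,3,5,8,8a-hexahydroazulen-6-yl trifluoromethanesulfonate
Product: 15 {[(3S,8R,8aS)-8-[(4-methoxybenzyl)oxy]-6,8a-dimethyl-3-[(triisopropylsilyl)oxy]-1,2,3,5,8,8a-hexahydroazulen-4-yl]oxy}dimethyl(phenyl)silane
Conditions: MeZnCl, Pd(PPh3)4 (5 mol%), THF, 0 °C to rt
Reagents that add atoms: methylzinc chloride, C[Zn]Cl
Why: Negishi coupling of an alkenyl triflate (oxidative addition of zerovalent palladium to the C–OTf bond, transmetalation, reductive elimination) should install the C6 methyl under neutral conditions that leave the silyl enol ether and the skipped diene untouched.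

Step 8
Reactants: 15 {[(3S,8R,8aS)-8-[(4-methoxybenzyl)oxy]-6,8a-dimethyl-3-[(triisopropylsilyl)oxy]-1,2,3,5,8,8a-hexahydroazulen-4-yl]oxy}dimethyl(phenyl)silane
Product: 16 (3S,3aR,8R,8aS)-3-hydroxy-8-[(4-methoxybenzyl)oxy]-6,8a-dimethyl-2,3,3a,5,8,8a-hexahydroazulen-4(1H)-one
Conditions: HF·pyridine, pyridine, THF, 0 °C to rt
Reagents that add atoms: none
Why: Fluoride-mediated desilylation under buffered acidic conditions should cleave the labile silyl enol ether first and protonate C3a on the β-face, opposite the angular methyl and the still-present C3 OTIPS group, to give the trans-fused ketone before the TIPS ether is removed, while the acidic medium avoids E1cB loss of the C3 oxygen and retro-aldol cleavage.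

Step 9
Reactants: 16 (3S,3aR,8R,8aS)-3-hydroxy-8-[(4-methoxybenzyl)oxy]-6,8a-dimethyl-2,3,3a,5,8,8a-hexahydroazulen-4(1H)-one
Product: 17 (3S,3aR,4S,8R,8aS)-8-[(4-methoxybenzyl)oxy]-6,8a-dimethyl-1,2,3,3a,4,5,8,8a-octahydroazulene-3,4-diol
Conditions: Me4NBH(OAc)3, MeCN/AcOH (1:1), −30 °C
Reagents that add atoms: none
Why: Evans–Saksena hydroxyl-directed reduction, in which the α-oriented C3 hydroxyl exchanges onto boron and delivers hydride through a six-membered transition state to the α-face of the C4 carbonyl, should give the 4β-alcohol (anti-1,3-diol) against the intrinsic bias imposed by the angular methyl.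

Step 10
Reactants: 17 (3S,3aR,4S,8R,8aS)-8-[(4-methoxybenzyl)oxy]-6,8a-dimethyl-1,2,3,3a,4,5,8,8a-octahydroazulene-3,4-diol
Product: 18 (3S,3aR,4S,8R,8aS)-3-hydroxy-8-[(4-methoxybenzyl)oxy]-6,8a-dimethyl-1,2,3,3a,4,5,8,8a-octahydroazulen-4-yl benzoate
Conditions: BzCl (1.05 equiv), pyridine, CH2Cl2, −40 to −20 °C
Reagents that add atoms: benzoyl chloride, O=C(Cl)c1ccccc1
Why: Kinetic site-selective acylation, in which the equatorial C4 hydroxyl on the seven-membered ring should react in preference to the C3 hydroxyl, which lies cis-1,3 to the angular methyl on the cyclopentane.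

Step 11
Reactants: 18 (3S,3aR,4S,8R,8aS)-3-hydroxy-8-[(4-methoxybenzyl)oxy]-6,8a-dimethyl-1,2,3,3a,4,5,8,8a-octahydroazulen-4-yl benzoate
Product: 19 (3aS,4S,8R,8aS)-8-[(4-methoxybenzyl)oxy]-6,8a-dimethyl-3-oxo-1,2,3,3a,4,5,8,8a-octahydroazulen-4-yl benzoate
Conditions: Dess–Martin periodinane, NaHCO3, CH2Cl2, 0 °C to rt
Reagents that add atoms: none
Why: Dess–Martin oxidation of the remaining secondary alcohol under buffered, non-basic conditions should give the cyclopentanone without C3a epimerisation or β-elimination of benzoate.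

Step 12
Reactants: 19 (3aS,4S,8R,8aS)-8-[(4-methoxybenzyl)oxy]-6,8a-dimethyl-3-oxo-1,2,3,3a,4,5,8,8a-octahydroazulen-4-yl benzoate
Product: 20 (3R,3aS,4S,8R,8aS)-3-hydroxy-8-[(4-methoxybenzyl)oxy]-6,8a-dimethyl-3-(propan-2-yl)-1,2,3,3a,4,5,8,8a-octahydroazulen-4-yl benzoate
Conditions: iPrMgCl, CeCl3 (anhydrous), THF, −78 °C; aq. NH4Cl at −78 °C
Reagents that add atoms: isopropylmagnesium chloride, CC(C)[Mg]Cl
Why: Organocerium 1,2-addition, in which the weakly basic, oxophilic isopropylcerium reagent should add to the enolisable β-acyloxy ketone faster than it enolises it, reduces it or attacks the benzoate, approaching C3 from the β-face anti to the axial angular methyl and so placing the tertiary hydroxyl α.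

Step 13
Reactants: 20 (3R,3aS,4S,8R,8aS)-3-hydroxy-8-[(4-methoxybenzyl)oxy]-6,8a-dimethyl-3-(propan-2-yl)-1,2,3,3a,4,5,8,8a-octahydroazulen-4-yl benzoate
Product: 21 (3R,3aS,4S,8R,8aS)-3,8-dihydroxy-6,8a-dimethyl-3-(propan-2-yl)-1,2,3,3a,4,5,8,8a-octahydroazulen-4-yl benzoate
Conditions: DDQ, CH2Cl2/pH 7 buffer, 0 °C
Reagents that add atoms: none
Why: Oxidative cleavage of the p-methoxybenzyl ether by DDQ (hydride abstraction to the oxocarbenium ion, then hydrolysis) should free the C8 allylic alcohol without touching the benzoate, the tertiary alcohol or the ring alkene.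

Step 14
Reactants: 21 (3R,3aS,4S,8R,8aS)-3,8-dihydroxy-6,8a-dimethyl-3-(propan-2-yl)-1,2,3,3a,4,5,8,8a-octahydroazulen-4-yl benzoate; 22 (2Z)-2-methylbut-2-enoic acid (angelic acid)
Product: 24 (3R,3aS,4S,8R,8aS)-4-(benzoyloxy)-3-hydroxy-6,8a-dimethyl-3-(propan-2-yl)-1,2,3,3a,4,5,8,8a-octahydroazulen-8-yl (2Z)-2-methylbut-2-enoate, via mixed anhydride 23 (not isolated)
Conditions: 22, 2,4,6-trichlorobenzoyl chloride, Et3N, toluene, rt; then 21, 80 °C
Reagents that add atoms: none
Why: Yamaguchi-type esterification through the preformed mixed anhydride without a nucleophilic catalyst, conditions that transfer the angeloyl group without Z-to-E isomerisation, should acylate only the secondary C8 alcohol because the tertiary C3 alcohol is inert.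

**Compound list**

The descriptor at C3a changes between 16–18 (R) and 19–24 (S) only because the CIP ranking of its neighbours changes; the geometry is the same throughout.

1 | 2-bromo-3-methylcyclopent-2-en-1-one | CC1=C(Br)C(=O)CC1 | starting material
2 | (1S)-2-bromo-3-methylcyclopent-2-en-1-ol | BrC1=C(C)CC[C@@H]1O | intermediate
3 | {[(1S)-2-bromo-3-methylcyclopent-2-en-1-yl]oxy}tri(propan-2-yl)silane | BrC1=C(C)CC[C@@H]1O[Si](C(C)C)(C(C)C)C(C)C | intermediate
4 | {(5S)-2-methyl-5-[(triisopropylsilyl)oxy]cyclopent-1-en-1-yl}lithium | [Li]C1=C(C)CC[C@@H]1O[Si](C(C)C)(C(C)C)C(C)C | intermediate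
5 | {(5S)-2-methyl-5-[(triisopropylsilyl)oxy]cyclopent-1-en-1-yl}(morpholin-4-yl)methanone | O=C(N1CCOCC1)C1=C(C)CC[C@@H]1O[Si](C(C)C)(C(C)C)C(C)C | intermediate
6 | [dimethyl(phenyl)silyl]{(5S)-2-methyl-5-[(triisopropylsilyl)oxy]cyclopent-1-en-1-yl}methanone | O=C([Si](C)(C)c1ccccc1)C1=C(C)CC[C@@H]1O[Si](C(C)C)(C(C)C)C(C)C | intermediate
7 | but-3-yn-2-one | CC(=O)C#C | starting material
8 | (4-methoxyphenyl)methanol | COc1ccc(CO)cc1 | starting material
9 | (3E)-4-[(4-methoxybenzyl)oxy]but-3-en-2-one | CC(=O)/C=C/OCc1ccc(OC)cc1 | intermediate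
10 | lithium (3E)-4-[(4-methoxybenzyl)oxy]buta-1,3-dien-2-olate | [Li+].[O-]C(=C)/C=C/OCc1ccc(OC)cc1 | intermediate
11 | lithium (4E)-1-[dimethyl(phenyl)silyl]-5-[(4-methoxybenzyl)oxy]-1-{(5S)-2-methyl-5-[(triisopropylsilyl)oxy]cyclopent-1-en-1-yl}-3-oxopent-4-en-1-olate (carbinol configuration not defined; it is lost in the Brook shift) | [Li+].[O-]C(CC(=O)/C=C/OCc1ccc(OC)cc1)([Si](C)(C)c1ccccc1)C1=C(C)CC[C@@H]1O[Si](C(C)C)(C(C)C)C(C)C | intermediate
12 | lithium (1S,2R)-2-{[dimethyl(phenyl)silyl]oxy}-1-{(E)-2-[(4-methoxybenzyl)oxy]ethenyl}-2-{(5S)-2-methyl-5-[(triisopropylsilyl)oxy]cyclopent-1-en-1-yl}cyclopropan-1-olate | [Li+].[O-][C@]1(/C=C/OCc2ccc(OC)cc2)C[C@@]1(O[Si](C)(C)c2ccccc2)C2=C(C)CC[C@@H]2O[Si](C(C)C)(C(C)C)C(C)C | intermediate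
13 | lithium (3S,8R,8aS)-4-{[dimethyl(phenyl)silyl]oxy}-8-[(4-methoxybenzyl)oxy]-8a-methyl-3-[(triisopropylsilyl)oxy]-1,2,3,5,8,8a-hexahydroazulen-6-olate | COc1ccc(CO[C@@H]2C=C([O-])CC(O[Si](C)(C)c3ccccc3)=C3[C@]2(C)CC[C@@H]3O[Si](C(C)C)(C(C)C)C(C)C)cc1.[Li+] | intermediate
14 | (3S,8R,8aS)-4-{[dimethyl(phenyl)silyl]oxy}-8-[(4-methoxybenzyl)oxy]-8a-methyl-3-[(triisopropylsilyl)oxy]-1,2,3,5,8,8a-hexahydroazulen-6-yl trifluoromethanesulfonate | COc1ccc(CO[C@@H]2C=C(OS(=O)(=O)C(F)(F)F)CC(O[Si](C)(C)c3ccccc3)=C3[C@]2(C)CC[C@@H]3O[Si](C(C)C)(C(C)C)C(C)C)cc1 | intermediate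
15 | {[(3S,8R,8aS)-8-[(4-methoxybenzyl)oxy]-6,8a-dimethyl-3-[(triisopropylsilyl)oxy]-1,2,3,5,8,8a-hexahydroazulen-4-yl]oxy}dimethyl(phenyl)silane | COc1ccc(CO[C@@H]2C=C(C)CC(O[Si](C)(C)c3ccccc3)=C3[C@]2(C)CC[C@@H]3O[Si](C(C)C)(C(C)C)C(C)C)cc1 | intermediate
16 | (3S,3aR,8R,8aS)-3-hydroxy-8-[(4-methoxybenzyl)oxy]-6,8a-dimethyl-2,3,3a,5,8,8a-hexahydroazulen-4(1H)-one | COc1ccc(CO[C@@H]2C=C(C)CC(=O)[C@@H]3[C@]2(C)CC[C@@H]3O)cc1 | intermediate
17 | (3S,3aR,4S,8R,8aS)-8-[(4-methoxybenzyl)oxy]-6,8a-dimethyl-1,2,3,3a,4,5,8,8a-octahydroazulene-3,4-diol | COc1ccc(CO[C@@H]2C=C(C)C[C@H](O)[C@@H]3[C@]2(C)CC[C@@H]3O)cc1 | intermediate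
18 | (3S,3aR,4S,8R,8aS)-3-hydroxy-8-[(4-methoxybenzyl)oxy]-6,8a-dimethyl-1,2,3,3a,4,5,8,8a-octahydroazulen-4-yl benzoate | COc1ccc(CO[C@@H]2C=C(C)C[C@H](OC(=O)c3ccccc3)[C@@H]3[C@]2(C)CC[C@@H]3O)cc1 | intermediate
19 | (3aS,4S,8R,8aS)-8-[(4-methoxybenzyl)oxy]-6,8a-dimethyl-3-oxo-1,2,3,3a,4,5,8,8a-octahydroazulen-4-yl benzoate | COc1ccc(CO[C@@H]2C=C(C)C[C@H](OC(=O)c3ccccc3)[C@@H]3[C@]2(C)CCC3=O)cc1 | intermediate
20 | (3R,3aS,4S,8R,8aS)-3-hydroxy-8-[(4-methoxybenzyl)oxy]-6,8a-dimethyl-3-(propan-2-yl)-1,2,3,3a,4,5,8,8a-octahydroazulen-4-yl benzoate | COc1ccc(CO[C@@H]2C=C(C)C[C@H](OC(=O)c3ccccc3)[C@@H]3[C@]2(C)CC[C@@]3(O)C(C)C)cc1 | intermediate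
21 | (3R,3aS,4S,8R,8aS)-3,8-dihydroxy-6,8a-dimethyl-3-(propan-2-yl)-1,2,3,3a,4,5,8,8a-octahydroazulen-4-yl benzoate | O[C@@H]1C=C(C)C[C@H](OC(=O)c2ccccc2)[C@@H]2[C@]1(C)CC[C@@]2(O)C(C)C | intermediate
22 | (2Z)-2-methylbut-2-enoic acid (angelic acid) | C/C=C(/C)C(=O)O | starting material
23 | (2Z)-2-methylbut-2-enoic 2,4,6-trichlorobenzoic anhydride | C/C=C(/C)C(=O)OC(=O)c1c(Cl)cc(Cl)cc1Cl | intermediate
24 | (3R,3aS,4S,8R,8aS)-4-(benzoyloxy)-3-hydroxy-6,8a-dimethyl-3-(propan-2-yl)-1,2,3,3a,4,5,8,8a-octahydroazulen-8-yl (2Z)-2-methylbut-2-enoate | C/C=C(/C)C(=O)O[C@@H]1C=C(C)C[C@H](OC(=O)c2ccccc2)[C@@H]2[C@]1(C)CC[C@@]2(O)C(C)C | target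

**Step count**

Total: 14 steps. Longest linear sequence: 13 steps (steps 1–4, then 6–14); step 5 is a one-step branch.

**Steps most likely to fail**

Step 6. What may go wrong: insufficient facial discrimination by the C3 silyl ether in the cyclopropane-forming event; γ-deprotonation of the acylsilane or a sluggish Brook shift because the allyl anion terminus is dialkyl-substituted; slow sigmatropic shift at the fully substituted alkene terminus; β-elimination of the PMB alkoxide from the enolate before triflation.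
Fallback (known chemistry: dirhodium-catalysed tandem cyclopropanation/Cope rearrangement of a vinyldiazoacetate), setting out from 3 and 9 and coming back at 16. Bromide 3 would be cross-coupled with the Reformatsky reagent BrZnCH2CO2Me (Pd(dba)2, P(t-Bu)3, THF) to methyl {(5S)-2-methyl-5-[(triisopropylsilyl)oxy]cyclopent-1-en-1-yl}acetate F1, and diazo transfer (4-acetamidobenzenesulfonyl azide, DBU, MeCN) would give methyl diazo{(5S)-2-methyl-5-[(triisopropylsilyl)oxy]cyclopent-1-en-1-yl}acetate F2. Wittig methylenation of 9 (Ph3P=CH2, THF) would give 1-methoxy-4-({[(1E)-3-methylbuta-1,3-dien-1-yl]oxy}methyl)benzene F3. Decomposition of F2 with Rh2(OAc)4, or with the enantiomer of dirhodium tetrakis[N-(4-dodecylbenzenesulfonyl)prolinate] that reinforces the substrate bias, in the presence of F3 should cyclopropanate the 1,1-disubstituted alkene, and the cis-divinylcyclopropane should rearrange through the same boat geometry to methyl (3S,8R,8aS)-8-[(4-methoxybenzyl)oxy]-6,8a-dimethyl-3-[(triisopropylsilyl)oxy]-1,2,3,5,8,8a-hexahydroazulene-4-carboxylate F4. Ester cleavage (Me3SnOH, 1,2-dichloroethane, 80 °C) would give (3S,8R,8aS)-8-[(4-methoxybenzyl)oxy]-6,8a-dimethyl-3-[(triisopropylsilyl)oxy]-1,2,3,5,8,8a-hexahydroazulene-4-carboxylic acid F5. Curtius rearrangement of F5 (diphenylphosphoryl azide, Et3N, toluene, 80 °C) to the vinyl isocyanate, followed by aqueous HF in MeCN (hydrolysis to the C4 ketone and cleavage of the TIPS ether), would deliver 16.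

Step 10. What may go wrong: poor site selectivity between the two secondary hydroxyls, double benzoylation, or benzoyl migration between the 1,3-related oxygens.
Fallback (the two oxygens differentiated by mechanism rather than by rate), setting out from 16 and coming back at 20. Evans–Tishchenko reduction of 16 with benzaldehyde and catalytic SmI2 (THF, −10 °C) would deliver hydride from the C3 hemiacetal to the α-face of C4 and leave the acyl group on the C3 oxygen, giving (3S,3aS,4S,8R,8aS)-4-hydroxy-8-[(4-methoxybenzyl)oxy]-6,8a-dimethyl-1,2,3,3a,4,5,8,8a-octahydroazulen-3-yl benzoate F6. Silylation (TESOTf, 2,6-lutidine) would give (3S,3aR,4S,8R,8aS)-8-[(4-methoxybenzyl)oxy]-6,8a-dimethyl-4-[(triethylsilyl)oxy]-1,2,3,3a,4,5,8,8a-octahydroazulen-3-yl benzoate F7, and reductive removal of the benzoate (i-Bu2AlH, CH2Cl2, −78 °C) would give (3S,3aR,4S,8R,8aS)-8-[(4-methoxybenzyl)oxy]-6,8a-dimethyl-4-[(triethylsilyl)oxy]-1,2,3,3a,4,5,8,8a-octahydroazulen-3-ol F8. Dess–Martin oxidation would give (3aS,4S,8R,8aS)-8-[(4-methoxybenzyl)oxy]-6,8a-dimethyl-4-[(triethylsilyl)oxy]-2,3a,4,5,8,8a-hexahydroazulen-3(1H)-one F9, and isopropylcerium addition (iPrMgCl, CeCl3, THF, −78 °C), now without an ester in the molecule, would give (3R,3aS,4S,8R,8aS)-8-[(4-methoxybenzyl)oxy]-6,8a-dimethyl-3-(propan-2-yl)-4-[(triethylsilyl)oxy]-1,2,3,3a,4,5,8,8a-octahydroazulen-3-ol F10. Desilylation (HF·pyridine, THF) would give (3R,3aS,4S,8R,8aS)-8-[(4-methoxybenzyl)oxy]-6,8a-dimethyl-3-(propan-2-yl)-1,2,3,3a,4,5,8,8a-octahydroazulene-3,4-diol F11, and benzoylation (BzCl, pyridine, DMAP), possible only at the secondary C4 hydroxyl, would give 20.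

Step 12. What may go wrong: enolisation or β-hydride reduction of the hindered ketone by the branched nucleophile, β-elimination of benzoate, attack at the ester, or insufficient β-face selectivity.
Fallback (sp2 nucleophile, then chemoselective hydrogenation), setting out from 19 and coming back at 20. Addition of isopropenylmagnesium bromide/CeCl3 (THF, −78 °C), a smaller nucleophile without β-hydride that enolises less, would give (3S,3aS,4S,8R,8aS)-3-hydroxy-8-[(4-methoxybenzyl)oxy]-6,8a-dimethyl-3-(prop-1-en-2-yl)-1,2,3,3a,4,5,8,8a-octahydroazulen-4-yl benzoate F12. Hydrogenation with RhCl(PPh3)3 (H2, 1 atm, benzene, rt), which should reduce the 1,1-disubstituted alkene and spare the trisubstituted ring alkene, would give 20.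

**Further compounds**

F1 | step 6 | methyl {(5S)-2-methyl-5-[(triisopropylsilyl)oxy]cyclopent-1-en-1-yl}acetate | COC(=O)CC1=C(C)CC[C@@H]1O[Si](C(C)C)(C(C)C)C(C)C
F2 | step 6 | methyl diazo{(5S)-2-methyl-5-[(triisopropylsilyl)oxy]cyclopent-1-en-1-yl}acetate | COC(=O)C(=[N+]=[N-])C1=C(C)CC[C@@H]1O[Si](C(C)C)(C(C)C)C(C)C
F3 | step 6 | 1-methoxy-4-({[(1E)-3-methylbuta-1,3-dien-1-yl]oxy}methyl)benzene | C=C(C)/C=C/OCc1ccc(OC)cc1
F4 | step 6 | methyl (3S,8R,8aS)-8-[(4-methoxybenzyl)oxy]-6,8a-dimethyl-3-[(triisopropylsilyl)oxy]-1,2,3,5,8,8a-hexahydroazulene-4-carboxylate | COc1ccc(CO[C@@H]2C=C(C)CC(C(=O)OC)=C3[C@]2(C)CC[C@@H]3O[Si](C(C)C)(C(C)C)C(C)C)cc1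
F5 | step 6 | (3S,8R,8aS)-8-[(4-methoxybenzyl)oxy]-6,8a-dimethyl-3-[(triisopropylsilyl)oxy]-1,2,3,5,8,8a-hexahydroazulene-4-carboxylic acid | COc1ccc(CO[C@@H]2C=C(C)CC(C(=O)O)=C3[C@]2(C)CC[C@@H]3O[Si](C(C)C)(C(C)C)C(C)C)cc1
F6 | step 10 | (3S,3aS,4S,8R,8aS)-4-hydroxy-8-[(4-methoxybenzyl)oxy]-6,8a-dimethyl-1,2,3,3a,4,5,8,8a-octahydroazulen-3-yl benzoate | COc1ccc(CO[C@@H]2C=C(C)C[C@H](O)[C@@H]3[C@]2(C)CC[C@@H]3OC(=O)c2ccccc2)cc1
F7 | step 10 | (3S,3aR,4S,8R,8aS)-8-[(4-methoxybenzyl)oxy]-6,8a-dimethyl-4-[(triethylsilyl)oxy]-1,2,3,3a,4,5,8,8a-octahydroazulen-3-yl benzoate | COc1ccc(CO[C@@H]2C=C(C)C[C@H](O[Si](CC)(CC)CC)[C@@H]3[C@]2(C)CC[C@@H]3OC(=O)c2ccccc2)cc1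
F8 | step 10 | (3S,3aR,4S,8R,8aS)-8-[(4-methoxybenzyl)oxy]-6,8a-dimethyl-4-[(triethylsilyl)oxy]-1,2,3,3a,4,5,8,8a-octahydroazulen-3-ol | COc1ccc(CO[C@@H]2C=C(C)C[C@H](O[Si](CC)(CC)CC)[C@@H]3[C@]2(C)CC[C@@H]3O)cc1
F9 | step 10 | (3aS,4S,8R,8aS)-8-[(4-methoxybenzyl)oxy]-6,8a-dimethyl-4-[(triethylsilyl)oxy]-2,3a,4,5,8,8a-hexahydroazulen-3(1H)-one | COc1ccc(CO[C@@H]2C=C(C)C[C@H](O[Si](CC)(CC)CC)[C@@H]3[C@]2(C)CCC3=O)cc1
F10 | step 10 | (3R,3aS,4S,8R,8aS)-8-[(4-methoxybenzyl)oxy]-6,8a-dimethyl-3-(propan-2-yl)-4-[(triethylsilyl)oxy]-1,2,3,3a,4,5,8,8a-octahydroazulen-3-ol | COc1ccc(CO[C@@H]2C=C(C)C[C@H](O[Si](CC)(CC)CC)[C@@H]3[C@]2(C)CC[C@@]3(O)C(C)C)cc1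
F11 | step 10 | (3R,3aS,4S,8R,8aS)-8-[(4-methoxybenzyl)oxy]-6,8a-dimethyl-3-(propan-2-yl)-1,2,3,3a,4,5,8,8a-octahydroazulene-3,4-diol | COc1ccc(CO[C@@H]2C=C(C)C[C@H](O)[C@@H]3[C@]2(C)CC[C@@]3(O)C(C)C)cc1
F12 | step 12 | (3S,3aS,4S,8R,8aS)-3-hydroxy-8-[(4-methoxybenzyl)oxy]-6,8a-dimethyl-3-(prop-1-en-2-yl)-1,2,3,3a,4,5,8,8a-octahydroazulen-4-yl benzoate | COc1ccc(CO[C@@H]2C=C(C)C[C@H](OC(=O)c3ccccc3)[C@@H]3[C@]2(C)CC[C@@]3(O)C(C)=C)cc1
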